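A direct plan would start from the ready-made phloroglucinol aldehyde A1, 2,4-dihydroxy-6-methoxybenzaldehyde, and would mask both of its phenols as MOM ethers to give the bis-ether A2.
It would then turn the aldehyde into the phenyl ketone A3 by a carbene-catalysed acyl-anion addition to benzyne, unmask the phenols to the benzophenone A4 and finish with a double C-prenylation in aqueous base.
(a) The acyl-anion addition to benzyne would be weak: an aldehyde flanked by two ortho alkoxy groups would form the Breslow intermediate slowly, so the aryne would be lost to side reactions.
(b) The MOM protection and its removal would be two steps that add nothing to the skeleton.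
(c) The closing double C-prenylation would fall on the most valuable material: O-alkylation, mono-alkylation and geminal, dearomatising dialkylation of the ambident phenoxide would compete and could hardly be steered.

**Plan of the new route**
Ring numbering: C1' carries the benzoyl group, C2' and C4' OH, C3' and C5' prenyl, C6' OMe.
The retrosynthesis cuts the ring bonds C1'–C2' and C1'–C6': C1' with its benzoyl group leaves as acetophenone, and C2'–C6' remain as the five ring carbons of the mirror-symmetric 2,6-dimethoxy-3,5-diprenyl-4H-pyran-4-one.
Enabling feature: with oxygens at C2', C4', C6' and identical prenyl groups at C3', C5', the benzene ring is symmetric about the C1'···C4' axis except for one O-methyl, so the symmetric pyranone maps onto it whichever methoxy-bearing carbon is attacked.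
The pyranone ring is made first (acidic cyclodehydration, before any acid-sensitive alkene is present), the prenyl groups are then fixed at C3 and C5 through two C–Br bonds, and the benzene ring arises last by exchange of the ring oxygen for the acetophenone methyl carbon.
The attacked carbon keeps its OMe (C6') and the other loses methanol (C2'–OH), so no phenol is protected, no arene is prenylated and no hindered aldehyde is acylated.
Key step: step 4

Remark on the chemistry: the oleum cyclodehydration of 3-oxopentanedioic diesters to 2,6-dialkoxy-4H-pyran-4-ones, a reaction type used for 2,4-dialkyl diesters, is assumed to extend to the unsubstituted diester 1.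

**Step 1**
Reactants: 1 dimethyl 3-oxopentanedioate
Product: 2 2,6-dimethoxy-4H-pyran-4-one
Conditions: oleum (20 % SO3 in H2SO4), 0 °C → rt; poured onto ice, NaHCO3, CH2Cl2 extraction
Reagents that add atoms: none
Why: Acid-mediated cyclodehydration of a 3-oxoglutaric diester, in which one ester oxygen of the dienol adds to the other protonated ester and water rather than methanol is lost because this leads to the aromatic 4-hydroxy-2,6-dimethoxypyrylium ion, released as the pyranone on quenching; no stereocentre is formed.

**Step 2**
Reactants: 2 2,6-dimethoxy-4H-pyran-4-one
Product: 3 3,5-dibromo-2,6-dimethoxy-4H-pyran-4-one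
Conditions: NBS (2.1 equiv), MeCN, 0 °C → rt
Reagents that add atoms: N-bromosuccinimide, O=C1CCC(=O)N1Br
Why: Electrophilic bromination of a 4-pyranone, in which C3 and C5 are the only C–H positions and each is the nucleophilic β-carbon of an O–C(OMe)=C ketene-acetal unit, so two equivalents of NBS should brominate both; no stereocentre is formed.

**Step 3**
Reactants: 3 3,5-dibromo-2,6-dimethoxy-4H-pyran-4-one; 4 tributyl(3-methylbut-2-en-1-yl)stannane (2.5 equiv)
Product: 5 2,6-dimethoxy-3,5-bis(3-methylbut-2-en-1-yl)-4H-pyran-4-one
Conditions: Pd(PPh3)4 (10 mol %), DMF, 90 °C
Reagents that add atoms: none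
Why: Migita–Kosugi–Stille cross-coupling, in which zerovalent palladium inserts into each C(sp2)–Br bond of the α-bromo enone units, the allylic stannane transmetalates and reductive elimination at the primary allyl terminus should give the linear prenyl groups exactly where the bromines stood, so O-alkylation and over-alkylation cannot occur; no stereocentre is formed.

**Step 4**
Reactants: 5 2,6-dimethoxy-3,5-bis(3-methylbut-2-en-1-yl)-4H-pyran-4-one; 6 acetophenone (1.3 equiv)
Product: 8 [2,4-dihydroxy-6-methoxy-3,5-bis(3-methylbut-2-en-1-yl)phenyl](phenyl)methanone, via ring-opened keto ester 7 (not isolated)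
Conditions: t-BuOK (3.0 equiv), THF, 0 °C → 60 °C; then 1 M HCl, 0 °C
Reagents that add atoms: none
Why: Proposed new method: the potassium enolate of 6 should add through carbon to C2 of 5 (equivalent to C6 by symmetry), the β-carbon of a vinylogous carbonate, and E1cB loss of the ring oxygen as a β-keto ester enolate opens the pyranone to 7, whose push-pull C4=C5 bond rotates freely through its dienolate. The C6 methylene of 7, acidified by the benzoyl group and the β-methoxy enone, then attacks the methyl ester carbonyl in a 6-exo-trig Claisen (Dieckmann-type) closure that forms the C1'–C2' bond, methoxide leaves and the cyclic triketone tautomerises irreversibly to the phloroglucinol, so that the ring oxygen of 5 is exchanged for the acetophenone methyl carbon. The closest known reaction types are the carbanion-induced ring transformation of pyranones and pyrylium salts into benzenes (for example with nitromethane), the addition–elimination of carbon nucleophiles at the methoxy-bearing carbon of 2,6-dimethoxy-4-pyranones and the Claisen cyclisation of 3,5,7-triketo esters to acylphloroglucinols. The step needs no site selectivity, because both methoxy-bearing carbons of 5 are equivalent, and the O-methyl pattern follows from the mechanism: the attacked carbon keeps its methoxy group (C6'–OMe), the ester carbon gives C2'–OH and the pyranone carbonyl gives C4'–OH. Competing loss of methoxide to a 2-phenacylpyranone is not a dead end, since methoxide re-addition reopens the ring towards the same arene, and the aldol of the C2 carbanion of 7 onto the benzoyl carbonyl cannot aromatise at a quaternary carbon and reverts, so both detours should drain to the aromatic phenoxide. No stereocentre is formed.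

**Compound list**
1 | dimethyl 3-oxopentanedioate | COC(=O)CC(=O)CC(=O)OC | starting material
2 | 2,6-dimethoxy-4H-pyran-4-one | COC1=CC(=O)C=C(OC)O1 | intermediate
3 | 3,5-dibromo-2,6-dimethoxy-4H-pyran-4-one | COC1=C(Br)C(=O)C(Br)=C(OC)O1 | intermediate
4 | tributyl(3-methylbut-2-en-1-yl)stannane | CCCC[Sn](CCCC)(CCCC)CC=C(C)C | starting material
5 | 2,6-dimethoxy-3,5-bis(3-methylbut-2-en-1-yl)-4H-pyran-4-one | COC1=C(CC=C(C)C)C(=O)C(CC=C(C)C)=C(OC)O1 | intermediate
6 | acetophenone | CC(=O)c1ccccc1 | starting material
7 | methyl (4E)-5-methoxy-2,4-bis(3-methylbut-2-en-1-yl)-3,7-dioxo-7-phenylhept-4-enoate (racemic and labile at C2, present as its enolate; the E isomer is the one that cyclises) | COC(=O)C(CC=C(C)C)C(=O)/C(CC=C(C)C)=C(/OC)CC(=O)c1ccccc1 | intermediate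
8 | [2,4-dihydroxy-6-methoxy-3,5-bis(3-methylbut-2-en-1-yl)phenyl](phenyl)methanone | COc1c(CC=C(C)C)c(O)c(CC=C(C)C)c(O)c1C(=O)c1ccccc1 | target

**Step count**
Total steps: 4. Longest linear sequence: 4 steps (1 → 2 → 3 → 5 → 8).

**Steps most likely to fail**

Step 4. Attack of the ketone enolate at the doubly donor-substituted, prenyl-flanked C2 may be slower than self-condensation of acetophenone, or the sequence may stall after loss of methoxide at the stage of an unreactive pyranone enolate. The fallback sets out from 5 and comes back at 8, and makes the two C–C bonds in separate operations. The preformed lithium enolate of 6 (LiN(SiMe3)2, THF, −78 → 0 °C) should replace one methoxy group of 5 by conjugate addition–elimination, a reaction type known for carbon nucleophiles on 2,6-dimethoxy-4-pyranones. This should give 2-methoxy-3,5-bis(3-methylbut-2-en-1-yl)-6-(2-oxo-2-phenylethyl)-4H-pyran-4-one F1, which is isolated. F1 is then isomerised with Mg(OMe)2 in MeOH at reflux. This is the base-induced opening of a 2-(2-oxoalkyl)-4-pyranone to a poly-β-carbonyl chain and its Claisen-type recyclisation to an acylphloroglucinol, and it should give 8.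

Step 3. Allylic transposition at palladium (reductive elimination at the tertiary terminus) may give 1,1-dimethylallyl groups, or protodebromination may intervene before the second coupling. The fallback sets out from 3 and comes back at 5. Double Stille coupling with allyltributylstannane (Pd(PPh3)4, DMF, 90 °C), where the allyl group has no regiochemical ambiguity, should give 2,6-dimethoxy-3,5-di(prop-2-en-1-yl)-4H-pyran-4-one F2. Cross-metathesis of both terminal alkenes with 2-methylbut-2-ene (second-generation Grubbs catalyst, RuCl2(=CHPh)(PCy3)(H2IMes), CH2Cl2, 40 °C) should then build the trisubstituted alkenes of 5.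

Step 1. Intermolecular self-condensation or C-sulfonation at the unsubstituted, strongly enolised α-positions may outrun ring closure. The fallback sets out from 1 and comes back at 3, and blocks the α-positions first. Br2 (2 equiv, CH2Cl2, 0 °C) should give dimethyl 2,4-dibromo-3-oxopentanedioate F3, a 2,4-disubstituted diester of the class for which the cyclodehydration is used; it would form as a mixture of diastereomers, which is of no consequence because both centres become sp2 carbons. Cyclodehydration of F3 in oleum should then give 3 directly, so that step 2 is no longer needed.

**Further compounds**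
F1 | step 4 | 2-methoxy-3,5-bis(3-methylbut-2-en-1-yl)-6-(2-oxo-2-phenylethyl)-4H-pyran-4-one | COC1=C(CC=C(C)C)C(=O)C(CC=C(C)C)=C(CC(=O)c2ccccc2)O1
F2 | step 3 | 2,6-dimethoxy-3,5-di(prop-2-en-1-yl)-4H-pyran-4-one | COC1=C(CC=C)C(=O)C(CC=C)=C(OC)O1
F3 | step 1 | dimethyl 2,4-dibromo-3-oxopentanedioate | COC(=O)C(Br)C(=O)C(Br)C(=O)OC
A1 | direct plan | 2,4-dihydroxy-6-methoxybenzaldehyde | COc1cc(O)cc(O)c1C=O
A2 | direct plan | 2-methoxy-4,6-bis(methoxymethoxy)benzaldehyde | COCOc1cc(OC)c(C=O)c(OCOC)c1
A3 | direct plan | [2-methoxy-4,6-bis(methoxymethoxy)phenyl](phenyl)methanone | COCOc1cc(OC)c(C(=O)c2ccccc2)c(OCOC)c1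
A4 | direct plan | (2,4-dihydroxy-6-methoxyphenyl)(phenyl)methanone | COc1cc(O)cc(O)c1C(=O)c1ccccc1
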